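Each of the two enolised 2,2,4,4-tetramethylcyclohexane-1,3,5-trione (syncarpic acid) rings is cut between the ring carbonyl carbon beside the side-chain-bearing sp2 carbon and the adjacent C(CH3)2 carbon. What remains, C(=O)–C(CH3)2–C(=O)–CH(CH3)2, is a ring-opened dimethylketene dimer. In one flask a thioacetate enolate opens the four-membered dione to an acyclic 3,5-diketo thioester; its isopropyl methine carbon, the only further enolisable site, then closes the six-membered ring by thio-Dieckmann acylation of the thioester carbon. The precursor is thus a cyclobutane-1,3-dione plus a two-carbon thioester. Knoevenagel condensation with isobutyraldehyde and a catalytic enantioselective double Friedel–Crafts-type Michael addition to isobutyrylphloroglucinol, which sets both methine stereocentres, finish the synthesis.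

Key step: step 1

Assumption: the quinine-derived squaramide is taken to give the R configuration at both methine carbons; should a trial at the mono-adduct stage show the opposite sense, its quinidine-derived pseudo-enantiomer is used instead, and isobutyrylphloroglucinol is treated as a catalogue compound.

Locants for the trione ring used below: C-1 carbonyl carbon (from the thioester), C-2 the carbon that later bears the side chain, C-3 carbonyl carbon, C-4 C(CH3)2, C-5 carbonyl carbon, C-6 C(CH3)2.

Step 1
Reactants: 1 2,2,4,4-tetramethylcyclobutane-1,3-dione (dimethylketene dimer); 2 S-tert-butyl thioacetate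
Product: 5 syncarpic acid (2,2,4,4-tetramethylcyclohexane-1,3,5-trione in its enol form), via cyclobutanol aldol adduct 3 (not isolated), via acyclic diketo thioester 4 (not isolated)
Conditions: 2, LiN(iPr)2 (1.1 equiv), THF, −78 °C; then 1, −78 to −20 °C; then LiN(iPr)2 (1.4 equiv), DMPU, −78 °C to rt; 1 M HCl
Reagents that add atoms: none
Why: The thioester lithium enolate adds to one carbonyl of the strained dione to give aldolate 3, whose four-membered ring opens by retro-Claisen C–C cleavage (the acylating ring opening known for dimethylketene dimer with alkoxide, amine and enolate nucleophiles) to the acyclic 3,5-diketo thioester 4, held after proton transfer as its C-2 enolate. Because C-4 is quaternary, the second portion of LiN(iPr)2 can remove only the isopropyl methine proton at C-6, and the resulting tetrasubstituted ketone enolate attacks the thioester carbon C-1 and expels tert-butylthiolate, a thio-Dieckmann (intramolecular Claisen) condensation that forms the C(=O)–C(CH3)2 bond and delivers the syncarpate anion. The closest known reactions are the methoxide-induced conversion of dimethylketene dimer into hexamethylcyclohexane-1,3,5-trione (ring opening, ester-enolate acylation, Dieckmann closure at a carbon of the same kind) and the Claisen cyclisation of polyketide 3,5-diketo (thio)esters to phloroglucinols. The one ring is closed in the favoured 6-(enolendo)-exo-trig mode and no stereocentre is formed. The step needs C- rather than O-acylation of the C-5/C-6 enolate and attack on an acyl carbon that lies within a β-keto thioester enolate: the lithium counter-ion in THF favours C-acylation, the thioester keeps more carbonyl character and a better leaving group than an oxo-ester, and the strongly acidic vinylogous-acid product is the thermodynamic sink into which a reversibly formed enol lactone can drain through thiolate re-opening.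

Step 2
Reactants: 5 syncarpic acid; 6 isobutyraldehyde (2-methylpropanal)
Product: 8 isobutylidene syncarpic acid (2,2,4,4-tetramethyl-6-(2-methylpropylidene)cyclohexane-1,3,5-trione), via piperidine Mannich base 7 (not isolated)
Conditions: piperidine (1.1 equiv), CH2Cl2, rt; then 1 M HCl, rt
Reagents that add atoms: none
Why: Knoevenagel condensation run as a Mannich reaction and elimination: piperidine and the aldehyde form an iminium ion that the acidic trione captures at C-2 to give zwitterion 7, which resists addition of a second trione, and acid then protonates nitrogen and triggers loss of piperidine to the exocyclic alkene; the trione is symmetric, so neither alkene geometry nor a stereocentre arises.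

Step 3
Reactants: 8 isobutylidene syncarpic acid (2.2 equiv); 9 isobutyrylphloroglucinol (2-methyl-1-(2,4,6-trihydroxyphenyl)propan-1-one)
Product: 11 myrtucommulone A (R configuration at both methine carbons), via mono-adduct 10 (not isolated)
Conditions: quinine-derived squaramide carrying a 3,5-bis(trifluoromethyl)benzylamino group (10 mol %), toluene/THF 9:1, −40 °C; aq. NaH2PO4 wash; chromatography
Reagents that add atoms: none
Why: Enantioselective Friedel–Crafts-type Michael addition of an acylphloroglucinol to an alkylidene cyclic 1,3-dione under bifunctional base/hydrogen-bond catalysis, in which the quinuclidine nitrogen engages the acidic phenol while the squaramide N–H bonds bind a ring carbonyl of 8, so that each of the two C-alkylations (at the free arene carbons C-3 and C-5) should occur on the alkene face set by the catalyst; the two methine stereocentres are set independently under catalyst control as R, which should leave the meso isomer as a minor, separable by-product.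

Compound list
1 | 2,2,4,4-tetramethylcyclobutane-1,3-dione (dimethylketene dimer) | CC1(C)C(=O)C(C)(C)C1=O | starting material
2 | S-tert-butyl thioacetate (S-tert-butyl ethanethioate) | CC(=O)SC(C)(C)C | starting material
3 | cyclobutanol aldol adduct, S-tert-butyl 2-(1-hydroxy-2,2,4,4-tetramethyl-3-oxocyclobutyl)ethanethioate (lithium alkoxide in the flask) | CC(C)(C)SC(=O)CC1(O)C(C)(C)C(=O)C1(C)C | intermediate
4 | acyclic diketo thioester, S-tert-butyl 4,4,6-trimethyl-3,5-dioxoheptanethioate (lithium enolate in the flask) | CC(C)C(=O)C(C)(C)C(=O)CC(=O)SC(C)(C)C | intermediate
5 | syncarpic acid, 2,2,4,4-tetramethylcyclohexane-1,3,5-trione drawn as its enol | CC1(C)C(=O)C=C(O)C(C)(C)C1=O | intermediate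
6 | isobutyraldehyde (2-methylpropanal) | CC(C)C=O | starting material
7 | piperidine Mannich base, 3-hydroxy-4,4,6,6-tetramethyl-2-[2-methyl-1-(piperidin-1-yl)propyl]cyclohex-2-ene-1,5-dione (racemic) | CC(C)C(N1CCCCC1)C1=C(O)C(C)(C)C(=O)C(C)(C)C1=O | intermediate
8 | isobutylidene syncarpic acid, 2,2,4,4-tetramethyl-6-(2-methylpropylidene)cyclohexane-1,3,5-trione | CC(C)C=C1C(=O)C(C)(C)C(=O)C(C)(C)C1=O | intermediate
9 | isobutyrylphloroglucinol, 2-methyl-1-(2,4,6-trihydroxyphenyl)propan-1-one | CC(C)C(=O)c1c(O)cc(O)cc1O | starting material
10 | mono-adduct, isobutyrylphloroglucinol carrying at C-3 one (1R)-1-(2-hydroxy-3,3,5,5-tetramethyl-4,6-dioxocyclohex-1-en-1-yl)-2-methylpropyl group | CC(C)C(=O)c1c(O)cc(O)c([C@H](C2=C(O)C(C)(C)C(=O)C(C)(C)C2=O)C(C)C)c1O | intermediate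
11 | myrtucommulone A, isobutyrylphloroglucinol carrying at C-3 and C-5 the same (1R)-1-(2-hydroxy-3,3,5,5-tetramethyl-4,6-dioxocyclohex-1-en-1-yl)-2-methylpropyl group | CC(C)C(=O)c1c(O)c([C@H](C2=C(O)C(C)(C)C(=O)C(C)(C)C2=O)C(C)C)c(O)c([C@H](C2=C(O)C(C)(C)C(=O)C(C)(C)C2=O)C(C)C)c1O | target

Total step count: 3
Longest linear sequence: 3 steps (1 to 5 to 8 to 11)

Steps most likely to fail, in order of risk

(a) The key step, step 1. The chain may open but not close: after proton transfer the thioester carbon lies within a chelated β-keto thioester enolate, so the second enolisation at C-6 and the C-acylation may be slow, and O-acylation or acylation of further dione may take over. The fallback blocks C-2 so that no acidic proton can form there, while the ring is still closed at the same bond. It sets out from 1: the sodium enolate of ethyl 1,3-dithiane-2-carboxylate (NaH, THF/DMF, 0 °C to reflux) opens the dione to ethyl 2-(2,2,4-trimethyl-3-oxopentanoyl)-1,3-dithiane-2-carboxylate F1. Its C-6 enolate cannot be quenched internally and should close by Dieckmann condensation onto the neutral ester, as in the formation of the hexamethyl trione, to give the spiro-dithiane trione F2. Skeletal nickel (Ni, from Ni–Al alloy) in ethanol then removes the sulfur, and the route is rejoined at 5.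

(b) The final step, step 3. Uncatalysed background addition and protonation of the catalyst by the acidic enol product may erode facial selectivity in either C-alkylation, so that the enantiomer and the meso isomer build up. The fallback gives up asymmetric catalysis for resolution. It sets out from 8 and 9: double addition with an achiral base (catalytic NaH, THF, rt) should give 11 together with its S,S enantiomer F3 and the meso isomer F4. The meso isomer is removed by chromatography or crystallisation, and the remaining racemate is separated by preparative HPLC on an amylose tris(3,5-dimethylphenylcarbamate) phase, which comes back to the route at 11.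

(c) The condensation, step 2. Over-reaction may occur: a second molecule of 5 may add in conjugate fashion to the newly formed alkene, or 8 may be lost by self-condensation during the acid-induced elimination. The fallback reaches the alkene by adjusting the oxidation level instead of by condensation. It sets out from 5: three-component reductive alkylation with 6, diethyl 2,6-dimethyl-1,4-dihydropyridine-3,5-dicarboxylate and catalytic L-proline (CH2Cl2, rt) should give 2-isobutyl syncarpic acid F5. Selenenylation at C-2 (PhSeCl, pyridine, CH2Cl2, 0 °C) gives the selenide F6. Oxidation (mCPBA, CH2Cl2, −78 to 0 °C) and syn-elimination of the selenoxide, which can only take a hydrogen from the side-chain CH2, return the route at 8.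

Further compounds
F1 | step 1 | ethyl 2-(2,2,4-trimethyl-3-oxopentanoyl)-1,3-dithiane-2-carboxylate | CCOC(=O)C1(SCCCS1)C(=O)C(C)(C)C(=O)C(C)C
F2 | step 1 | 8,8,10,10-tetramethyl-1,5-dithiaspiro[5.5]undecane-7,9,11-trione | CC1(C)C(=O)C(C)(C)C(=O)C2(SCCCS2)C1=O
F3 | step 3 | S,S enantiomer of myrtucommulone A | CC(C)C(=O)c1c(O)c([C@@H](C2=C(O)C(C)(C)C(=O)C(C)(C)C2=O)C(C)C)c(O)c([C@@H](C2=C(O)C(C)(C)C(=O)C(C)(C)C2=O)C(C)C)c1O
F4 | step 3 | meso (R,S) isomer of myrtucommulone A | CC(C)C(=O)c1c(O)c([C@H](C2=C(O)C(C)(C)C(=O)C(C)(C)C2=O)C(C)C)c(O)c([C@@H](C2=C(O)C(C)(C)C(=O)C(C)(C)C2=O)C(C)C)c1O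
F5 | step 2 | 2-isobutyl syncarpic acid, 3-hydroxy-4,4,6,6-tetramethyl-2-(2-methylpropyl)cyclohex-2-ene-1,5-dione | CC(C)CC1=C(O)C(C)(C)C(=O)C(C)(C)C1=O
F6 | step 2 | 2,2,4,4-tetramethyl-6-(2-methylpropyl)-6-(phenylselanyl)cyclohexane-1,3,5-trione | CC(C)CC1([Se]c2ccccc2)C(=O)C(C)(C)C(=O)C(C)(C)C1=O
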